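A factor of 4.00 in free catalyst, from the west run to the south-west run, buys you a factor of 1.50 in the time to about the same left-handed product, so I take the dissolving of the solid reagent as the rate-limiting step for much of a run.

| flask | left-handed substrate | right-handed substrate | solid reagent | free catalyst | remark |
|---|---|---|---|---|---|
| west | 0.28 M | 0.28 M | 2 equiv | 5.5 mol% | run made earlier |
| south-west | 0.28 M | 0.28 M | 2 equiv | 22 mol% | run made earlier |
| north-east | 0.14 M | 0.14 M | 2 equiv | 11 mol% | run made earlier |
| flask | 0.28 M | 0.28 M | 2.00 equiv | 11 mol% |  |

| run | time / min | left-handed product / % | left-handed substrate / % |
|---|---|---|---|
| west | 0.200 | 6 | 41 |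
| west | 0.417 | 17 | 33 |
| west | 1.00 | 44 | 7 |
| west | 2.50 | 51 | 0 |
| south-west | 0.667 | 42 | 8 |
| south-west | 1.33 | 49 | 1 |
| south-west | 2.00 | 51 | 0 |
| south-west | 2.50 | 48 | 1 |
| north-east | 0.200 | 12 | 38 |
| north-east | 0.417 | 27 | 19 |
| north-east | 1.00 | 51 | 2 |
| north-east | 2.50 | 52 | 1 |

(standard deviation of a reading: 2 percentage points)

1. apparent order in free catalyst when 50% of the left-handed substrate and right-handed substrate together are converted (percent change of the rate of making left-handed product for one percent more free catalyst charged)
2. factor on the rate of making left-handed product when 50% of the left-handed substrate and right-handed substrate together are converted if free catalyst is charged twice over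

Suppose dissolving slows in proportion to the distance from saturation, while demand grows with catalyst. The order in free catalyst then equals the fraction of saturation reached, which is one minus the rate over the dissolving ceiling, and doubling the catalyst multiplies the rate by two over (two minus that order). In the south-west run the average rate of making left-handed product up to 0.667 min reads 0.630 /min of the charge, which I take as a rough floor for the ceiling, and the average rate from 0.667 min to 1.33 min, a stretch in which the product nears its stop, reads 0.106 /min, which gives an order of 0.832. The weak link is that this run holds twice the flask's catalyst. The west run has the same charge of solid reagent, so I keep that ceiling for it, and its average rate from 1.00 min to 2.50 min of 0.0467 /min gives an order of 0.926, at half the flask's loading. Both rates are averages over stretches that run up to the stop of the product, not the rate at one moment, so this is a rough reckoning. So for the flask I commit to the mean, the headroom, meaning the fraction of the ceiling left unused, of 0.879, and to a doubling factor of 1.78; both lean on differences of readings with a scatter of 2 percentage points.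

The forecast gave 0.95 and 1.93, arguing that “The remaining left-handed substrate at fixed conversion is set by selectivity, not catalyst loading.”

The flask gives 0.85 and 1.68, so my headroom of 0.879 is higher by 0.0290, and my factor is higher by a ratio of 1.06.

    partner + catalyst intermediate A → free catalyst + left-handed product (k = 22.0 /M/s)
    free catalyst + right-handed substrate ⇌ catalyst intermediate B (K = 5.80 /M, k = 190 /M/s)
    free catalyst + left-handed substrate ⇌ catalyst intermediate A (K = 9.20 /M, k = 110 /M/s)
    partner + catalyst intermediate B → free catalyst + right-handed product (k = 0.310 /M/s)
    solid reagent ⇌ partner, rate k5*(cs5 - [partner]) while solid is left; crystals form when [partner] > cs5 (solubility = 0.130 M, k = 0.0540 /s)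

In the flask at 0.733 min, partner, the dissolved solid reagent, is made 1.23 times faster than it is used up, each step taken net. At 4.00 min that ratio is lower, at 1.03, with c(partner) at 0.120 M, which is 0.921 of its solubility.

(Readings and results come from a simulation from invented constants; scatter was added.)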